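**Retrosynthetic overview**
1. The target is the threo-(7R,8R) 8-O-4' neolignan (C23H30O8). Its C9 CH2OH comes from reductive removal of an N-acyl oxazolidinone, with the C7 hydroxyl masked as a TBS ether for that step.
2. The key disconnection is C7–C8. An intermolecular Evans syn aldol joins the boron enolate of an N-(aryloxyacetyl)-(S)-4-benzyloxazolidinone to 3,4,5-trimethoxybenzaldehyde and sets both stereocenters at once (syn = threo).
3. The C8–O(aryl) bond is made first, before any stereocenter exists, by Williamson alkylation of 4-allyl-2,6-dimethoxyphenol with ethyl bromoacetate. Saponification and N-acylation of the auxiliary follow.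
4. No ring is formed. Both benzene rings are bought fully substituted, and the oxazolidinone ring is bought, carried along and released intact.

Assumption: 4-allyl-2,6-dimethoxyphenol (methoxyeugenol, a flavour chemical) counts as a cheap commercial starting material. Lignan numbering is used in the comments (C7 carbinol, C8 aryloxy carbon, C9 CH2OH).

**Step 1**
Reactants: 1 4-allyl-2,6-dimethoxyphenol; 2 ethyl bromoacetate
Product: 3 ethyl 2-(4-allyl-2,6-dimethoxyphenoxy)acetate
Conditions: K2CO3 (2 equiv), acetone, reflux, 12 h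
Reagents that add atoms: ethyl bromoacetate (2), CCOC(=O)CBr
Why: Williamson ether synthesis, in which the phenoxide of 1 displaces bromide from the very reactive α-bromo ester by SN2, while K2CO3 in acetone is far too weak to move the allyl double bond into conjugation.

**Step 2**
Reactants: 3 ethyl 2-(4-allyl-2,6-dimethoxyphenoxy)acetate
Product: 4 2-(4-allyl-2,6-dimethoxyphenoxy)acetic acid
Conditions: LiOH·H2O (2 equiv), THF/H2O 3:1, rt; then 1 M HCl to pH 2
Reagents that add atoms: lithium hydroxide (its oxygen becomes the acid OH), [Li+].[OH-]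
Why: Saponification of an unhindered ethyl ester runs cleanly at room temperature, no stereocenter is present, and the aryl ethers and the allyl group are inert to LiOH.

**Step 3**
Reactants: 4 2-(4-allyl-2,6-dimethoxyphenoxy)acetic acid; 5 (S)-4-benzyl-1,3-oxazolidin-2-one
Product: 7 (S)-3-[2-(4-allyl-2,6-dimethoxyphenoxy)acetyl]-4-benzyl-1,3-oxazolidin-2-one, via mixed pivalic anhydride 6 (not isolated)
Conditions: PivCl (1.05 equiv), Et3N (2.5 equiv), THF, −20 °C, 1 h; then LiCl (1.1 equiv), 5 (1.0 equiv), −20 °C → rt, 12 h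
Reagents that add atoms: (S)-4-benzyl-1,3-oxazolidin-2-one (5), O=C1N[C@@H](Cc2ccccc2)CO1; pivaloyl chloride (atoms held in 6 only), CC(C)(C)C(=O)Cl
Why: N-acylation of an Evans auxiliary by the mixed-anhydride method, in which the LiCl/Et3N-activated oxazolidinone attacks the open aryloxyacetyl carbonyl of 6 because the tert-butyl group shields the pivaloyl carbonyl, and C4 of the auxiliary is not touched.

**Step 4**
Reactants: 7 (S)-3-[2-(4-allyl-2,6-dimethoxyphenoxy)acetyl]-4-benzyl-1,3-oxazolidin-2-one; 8 3,4,5-trimethoxybenzaldehyde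
Product: 11 (S)-4-benzyl-3-[(2S,3R)-2-(4-allyl-2,6-dimethoxyphenoxy)-3-hydroxy-3-(3,4,5-trimethoxyphenyl)propanoyl]-1,3-oxazolidin-2-one, via Z-dibutylboron enolate 9 (not isolated), via dibutylboron aldolate 10 (not isolated)
Conditions: Bu2BOTf (1.2 equiv), Et3N (1.4 equiv), CH2Cl2, −78 → 0 °C, 1 h; 8 (1.2 equiv), −78 °C, 1 h → 0 °C, 2 h; then pH 7 phosphate buffer, MeOH, 30% H2O2, 0 °C, 1 h
Reagents that add atoms: 3,4,5-trimethoxybenzaldehyde (8), COc1cc(C=O)cc(OC)c1OC; dibutylboron triflate (atoms held in 9 and 10 only), CCCCB(CCCC)OS(=O)(=O)C(F)(F)F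
Why: Evans syn aldol reaction, in which soft enolisation gives only the Z-boron enolate 9, which adds to 8 through a closed Zimmerman–Traxler chair whose one enolate face is blocked by the benzyl group of the (S)-auxiliary, so both new stereocenters are set together as (2S,3R), the syn (threo) array that becomes (7R,8R) in the target.

**Step 5**
Reactants: 11 the syn aldol adduct
Product: 12 (S)-4-benzyl-3-[(2S,3R)-2-(4-allyl-2,6-dimethoxyphenoxy)-3-[(tert-butyldimethylsilyl)oxy]-3-(3,4,5-trimethoxyphenyl)propanoyl]-1,3-oxazolidin-2-one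
Conditions: TBSOTf (1.3 equiv), 2,6-lutidine (2 equiv), CH2Cl2, −78 → 0 °C
Reagents that add atoms: tert-butyldimethylsilyl triflate, CC(C)(C)[Si](C)(C)OS(=O)(=O)C(F)(F)F
Why: O-silylation with a silyl triflate and a hindered non-nucleophilic base forms only an O–Si bond, so C7 and C8 keep their configuration and the aldol is locked against retro-aldol cleavage in the following hydride step.

**Step 6**
Reactants: 12 the TBS-protected aldol adduct
Product: 13 (2R,3R)-2-(4-allyl-2,6-dimethoxyphenoxy)-3-[(tert-butyldimethylsilyl)oxy]-3-(3,4,5-trimethoxyphenyl)propan-1-ol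
Conditions: LiBH4 (2 equiv), MeOH (2 equiv), THF, 0 °C, 2 h
Reagents that add atoms: none
Why: Reductive cleavage of the Evans auxiliary, in which the methoxyborohydride made from LiBH4 and MeOH attacks the exocyclic imide carbonyl and reduces the released aldehyde at once, no bond at C7 or C8 is broken (the C8 label changes from S to R only because CH2OH ranks below C7), and the isolated allyl group is not hydroborated at 0 °C.

**Step 7**
Reactants: 13 the mono-TBS diol
Product: 14 (1R,2R)-2-(4-allyl-2,6-dimethoxyphenoxy)-1-(3,4,5-trimethoxyphenyl)propane-1,3-diol (target)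
Conditions: TBAF (1.0 M in THF, 1.5 equiv), THF, 0 °C → rt
Reagents that add atoms: none
Why: Fluoride-mediated desilylation is driven by the strong Si–F bond and cleaves only the O–Si bond, so C7 is retained, any silyl migration to O9 is harmless because both positions end up free, and the non-acidic medium avoids ionisation of the electron-rich benzylic alcohol.

**Compound list**
1 | 4-allyl-2,6-dimethoxyphenol (methoxyeugenol) | C=CCc1cc(OC)c(O)c(OC)c1 | starting material
2 | ethyl bromoacetate | CCOC(=O)CBr | starting material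
3 | ethyl 2-(4-allyl-2,6-dimethoxyphenoxy)acetate | C=CCc1cc(OC)c(OCC(=O)OCC)c(OC)c1 | intermediate
4 | 2-(4-allyl-2,6-dimethoxyphenoxy)acetic acid | C=CCc1cc(OC)c(OCC(=O)O)c(OC)c1 | intermediate
5 | (S)-4-benzyl-1,3-oxazolidin-2-one | O=C1N[C@@H](Cc2ccccc2)CO1 | starting material
6 | 2-(4-allyl-2,6-dimethoxyphenoxy)acetic pivalic anhydride (formed and consumed in the flask) | C=CCc1cc(OC)c(OCC(=O)OC(=O)C(C)(C)C)c(OC)c1 | intermediate
7 | (S)-3-[2-(4-allyl-2,6-dimethoxyphenoxy)acetyl]-4-benzyl-1,3-oxazolidin-2-one | C=CCc1cc(OC)c(OCC(=O)N2C(=O)OC[C@@H]2Cc3ccccc3)c(OC)c1 | intermediate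
8 | 3,4,5-trimethoxybenzaldehyde | COc1cc(C=O)cc(OC)c1OC | starting material
9 | (Z)-dibutylboron enolate of 7 (formed and consumed in the flask) | C=CCc1cc(OC)c(O/C=C(\OB(CCCC)CCCC)N2C(=O)OC[C@@H]2Cc3ccccc3)c(OC)c1 | intermediate
10 | O-dibutylboryl aldolate of 11, (2S,3R) (formed and consumed in the flask) | C=CCc1cc(OC)c(O[C@H](C(=O)N2C(=O)OC[C@@H]2Cc3ccccc3)[C@H](OB(CCCC)CCCC)c4cc(OC)c(OC)c(OC)c4)c(OC)c1 | intermediate
11 | (S)-4-benzyl-3-[(2S,3R)-2-(4-allyl-2,6-dimethoxyphenoxy)-3-hydroxy-3-(3,4,5-trimethoxyphenyl)propanoyl]-1,3-oxazolidin-2-one | C=CCc1cc(OC)c(O[C@H](C(=O)N2C(=O)OC[C@@H]2Cc3ccccc3)[C@H](O)c4cc(OC)c(OC)c(OC)c4)c(OC)c1 | intermediate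
12 | (S)-4-benzyl-3-[(2S,3R)-2-(4-allyl-2,6-dimethoxyphenoxy)-3-[(tert-butyldimethylsilyl)oxy]-3-(3,4,5-trimethoxyphenyl)propanoyl]-1,3-oxazolidin-2-one | C=CCc1cc(OC)c(O[C@H](C(=O)N2C(=O)OC[C@@H]2Cc3ccccc3)[C@H](O[Si](C)(C)C(C)(C)C)c4cc(OC)c(OC)c(OC)c4)c(OC)c1 | intermediate
13 | (2R,3R)-2-(4-allyl-2,6-dimethoxyphenoxy)-3-[(tert-butyldimethylsilyl)oxy]-3-(3,4,5-trimethoxyphenyl)propan-1-ol | C=CCc1cc(OC)c(O[C@H](CO)[C@H](O[Si](C)(C)C(C)(C)C)c2cc(OC)c(OC)c(OC)c2)c(OC)c1 | intermediate
14 | (1R,2R)-2-(4-allyl-2,6-dimethoxyphenoxy)-1-(3,4,5-trimethoxyphenyl)propane-1,3-diol, threo-(7R,8R) | C=CCc1cc(OC)c(O[C@H](CO)[C@H](O)c2cc(OC)c(OC)c(OC)c2)c(OC)c1 | target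

**Totals**
Total step count: 7. Longest linear sequence: 7 steps (1 → 3 → 4 → 7 → 11 → 12 → 13 → 14). Compounds 2, 5 and 8 are bought.

**Three steps most likely to fail**

Step 4 (aldol). The bulky, Lewis-basic 2,6-dimethoxyaryloxy group could slow enolisation, and the electron-rich aldehyde is a modest electrophile. Either effect could lower conversion or the diastereomer ratio.

The fallback sets out from 3 and comes back at 14. It replaces auxiliary control by catalytic control. Ester 3 is deprotonated with LiHMDS (2.2 equiv, THF, −78 °C) and C-acylated with commercial 3,4,5-trimethoxybenzoyl chloride in a crossed Claisen condensation. This gives the configurationally labile β-keto ester ethyl 2-(4-allyl-2,6-dimethoxyphenoxy)-3-oxo-3-(3,4,5-trimethoxyphenyl)propanoate F1.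

Noyori asymmetric transfer hydrogenation with dynamic kinetic resolution follows (RuCl[(S,S)-TsDPEN](p-cymene), HCO2H/Et3N 5:2, 30 °C). It delivers hydride in the sense that converts acetophenone into (S)-1-phenylethanol, which corresponds to 7R here, and it favours the syn isomer. The product is ethyl (2S,3R)-2-(4-allyl-2,6-dimethoxyphenoxy)-3-hydroxy-3-(3,4,5-trimethoxyphenyl)propanoate F2. LiAlH4 (THF, 0 °C) then reduces the ester of F2 to give 14.

Step 6 (reductive cleavage). The exocyclic carbonyl sits between the aryloxy and silyloxy groups, so hydride may attack the ring carbonyl instead and open the oxazolidinone.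

The fallback sets out from 12 and comes back at 13. LiSEt (EtSH, n-BuLi, THF, 0 °C) is a small, soft nucleophile that attacks only the exocyclic carbonyl. It converts 12 into the thioester S-ethyl (2S,3R)-2-(4-allyl-2,6-dimethoxyphenoxy)-3-[(tert-butyldimethylsilyl)oxy]-3-(3,4,5-trimethoxyphenyl)propanethioate F3. LiAlH4 (Et2O, 0 °C) reduces F3 to 13.

Step 5 (silylation). The crowded benzylic hydroxyl may silylate slowly, and the Lewis-acidic triflate could trigger retro-aldol cleavage or ionisation at C7.

The fallback sets out from 11 and comes back at 14, leaving out the protecting group. Compound 11 is reduced directly with NaBH4 (4 equiv, THF/H2O 4:1, 0 °C → rt). The free hydroxyl binds boron and steers hydride to the exocyclic carbonyl, at the price of some retro-aldol risk. The new compounds of this fallback are: none F0.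

**Further compounds**
F1 | step 4 | ethyl 2-(4-allyl-2,6-dimethoxyphenoxy)-3-oxo-3-(3,4,5-trimethoxyphenyl)propanoate (racemic, C2 labile) | C=CCc1cc(OC)c(OC(C(=O)OCC)C(=O)c2cc(OC)c(OC)c(OC)c2)c(OC)c1
F2 | step 4 | ethyl (2S,3R)-2-(4-allyl-2,6-dimethoxyphenoxy)-3-hydroxy-3-(3,4,5-trimethoxyphenyl)propanoate | C=CCc1cc(OC)c(O[C@H](C(=O)OCC)[C@H](O)c2cc(OC)c(OC)c(OC)c2)c(OC)c1
F3 | step 6 | S-ethyl (2S,3R)-2-(4-allyl-2,6-dimethoxyphenoxy)-3-[(tert-butyldimethylsilyl)oxy]-3-(3,4,5-trimethoxyphenyl)propanethioate | C=CCc1cc(OC)c(O[C@H](C(=O)SCC)[C@H](O[Si](C)(C)C(C)(C)C)c2cc(OC)c(OC)c(OC)c2)c(OC)c1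
F0 | step 5 | none | none
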